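## The problem

Target 30 is a hydroazulene sesquiterpenoid ester. In the skeleton numbering used throughout, the five-membered ring is C1(CH3)–C2–C3–C4(OH, isopropyl)–C5 and the seven-membered ring is C5–C6(O-aroyl)–C7–C8(CH3)–C9–C10–C1; the rings are cis-fused along C1–C5 and C8–C9 carries an epoxide. Of the six stereocentres, C1 is quaternary and C4 is a tertiary carbinol; the C1 methyl group, H5 and the epoxide oxygen lie on the convex face of the folded bicycle, and the oxygens on C4 and C6 point into the fold. C4 and C5 are neighbours and can be made together as one epoxide; C5 can then set C1 through the ring fusion, and the shape of the cis-fused bicycle can direct a hydride to C6 and an oxidant to C8=C9 from the convex face. Three groups are fragile: the tertiary C4 alcohol (an aldol while C6 is a ketone, and prone to ionise under acid), the trisubstituted epoxide (acid), and the phenolic benzoate (strong base, nucleophiles). The feature that opens the structure is the pair of oxygens flanking C5: a tertiary oxygen on C4 beside an oxygen on C6 is what remains when a C4–C5 epoxide ionises at C5 into a 2-silyloxyallyl cation C5–C6–C7, and C1, C10, C9, C8 are the four carbons of a diene that can capture that cation at both ends. One (4+3) event can therefore form C1–C5 and C7–C8 and close both rings, but it leaves the ring alkene at C9=C10, one position away from where the epoxide needs it.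

## Retrosynthesis

**Phenol and epoxide (30 ⇒ 29 ⇒ 28).** The benzyl–oxygen bond of 29 is cut last and the two epoxide C–O bonds before it, which leads to alkene 28. This keeps the acid-labile epoxide and the free phenol out of every other step. A benzyl ether is preferred to an acyl group on the phenol because an aryl acetate could pass its acetyl group to the hindered C6 alcohol during esterification, and at the point of hydrogenolysis no alkene remains. The epoxidation has to come from the convex face, anti to the C6 ester, under neutral conditions.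

**Alkene position (28 ⇒ 27).** No skeletal bond is cut; the C8=C9 alkene of 28 is traced back to the C9=C10 alkene of 27, which is what the cycloaddition delivers. A hydrogen-atom-transfer catalyst was set aside: such catalysts engage 1,2-disubstituted alkenes poorly, and the trisubstituted product would be the better substrate, so the alkene would scramble toward C7 through the tertiary C8 radical. A metal hydride acting by insertion and β-hydride elimination (RuHCl(CO)(PPh3)3) places the metal on secondary C9 only and can leave C8=C9 only through a tertiary alkyl. The shift is done on the ester: at the ketone stage the alkene would run into conjugation, and with a free C6 alcohol any over-migrated isomer would be an allylic alcohol that the catalyst converts to a ketone.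

**Ester and C6 carbinol (27 ⇒ 25 + 26; 25 ⇒ 24 ⇒ 23).** Cutting the C6–O acyl bond gives diol 25 and acid chloride 26; only the secondary alcohol can be acylated. The C6–H bond is cut next, taking 24 back to ketone 23. The silyl group stays on the C4 oxygen until the ketone is reduced, because the free β-hydroxy ketone could undergo retro-aldol cleavage. It is removed (24 to 25) before acylation to relieve crowding in the fold. The hydride has to add from the convex face.

**Both rings (23 ⇒ 22).** C1–C5 and C7–C8 are cut together. This removes both rings and three stereocentres and leaves an acyclic triene, 22, whose only stereocentres are the two epoxide carbons. Cutting C4–C5 (aldol) or C7–C8 alone would leave a seven-membered ring still to be made. The forward reaction must transfer the epoxide configuration to C5 with inversion, give the cis fusion, and close the seven-membered ring in preference to a five-membered one.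

**Enol silane and methyl ketone (22 ⇒ 20 ⇒ 19 ⇒ 17 + 18 ⇒ 16).** The O–Si bond is cut to ketone 20, and the C6–C7 bond to aldehyde 17 and methylmagnesium bromide 18, with carbinol 19 between them. Epoxy alcohol 16 is the oxidation-level precursor of 17. This three-step adjustment is accepted because it lets the epoxide be made on a primary allylic alcohol, the substrate class for which asymmetric epoxidation is most reliable.

**Epoxide (16 ⇒ 15 ⇒ 14).** The two C–O bonds are cut to allylic alcohol 15, obtained from ester 14. A Sharpless epoxidation sets C4 and C5 in one step, and the diene is not touched because it has no directing hydroxyl group.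

**Trisubstituted alkene (14 ⇒ 12 + 13).** The C4–isopropyl bond is cut to ynoate 12 and isopropylmagnesium bromide 13. A Horner–Wadsworth–Emmons reaction of the corresponding isopropyl ketone would distinguish isopropyl from a primary alkyl group only weakly. syn-Carbocupration fixes the (2E) geometry by mechanism, and this geometry decides the relative configuration of the epoxide.

**Ynoate and diene (12 ⇒ 9 + 10; 9 ⇒ 7 + 8).** The C5–C6 bond is cut to dienyne 9 and ethyl chloroformate 10. The C8=C9 alkene is cut to (Z)-enal 7 and 1,1-diiodoethane 8. The diene is installed early, while the molecule is small and carries no base-sensitive group, and an (E)-selective chromium alkylidenation is chosen over ylide chemistry.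

**Chain with the (Z)-alkene (7 ⇒ 6 ⇒ 3 + 4 ⇒ 1).** Enal 7 comes from alcohol 6, the alkyne carbon from Ohira–Bestmann reagent 4 and aldehyde 3, and 3 from neryl acetate 1 by cleavage of the isopropylidene alkene. Compound 1 supplies C1, its methyl group, C2, C3, C4, C9, C10 and the (Z)-C1=C10 geometry.

## Roads not taken

**Alternative 1:** rhodium vinylcarbenoid cyclopropanation followed by Cope rearrangement. The cut is C7–C8 and C1–C10. Rh2(R-DOSP)4 would decompose methyl 2-diazobut-3-enoate A1; the carbenoid (C8, with C9 and C10 as its vinyl group) would cyclopropanate the terminal enol ether alkene C6=C7 of silyloxydiene A2, and the cis-dialkenylcyclopropane would rearrange to hydroazulenone A3.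
- Merits: two small achiral fragments, catalytic asymmetric creation of quaternary C1, and a ring alkene already at C8=C9. In that last respect this road is better than the chosen one, which has to move its alkene.
- Weak points: A3 carries an ester at C8 where a methyl group is needed. C4 is a ketone, so isopropyl must be added to a hindered, enolisable cyclopentanone with face control. C5 is sp2, so H5 would be introduced by protonation next to the C6 carbonyl with nothing to enforce the cis fusion. The Cope step must form the quaternary centre at the tetrasubstituted β-carbon of an enone, and A1 cyclises readily to a pyrazole.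
- Comparison: the chosen plan has C4, C5 and C1 under the control of one epoxide, and C4, C6 and the C8 methyl group arrive at the right oxidation level.

**Alternative 2:** asymmetric conjugate methylation relayed into an aldol closure. The cut is C1–CH3 and C4–C5. AlMe3 with copper thiophene-2-carboxylate (monovalent copper) and a chiral phosphoramidite would add methyl to C1 of cycloheptadienone A4, and the C5 aluminium enolate would attack the tethered isopropyl ketone to give hydroxy ketone A5.
- Merits: catalytic and asymmetric, and A5 already has the C8 methyl group and the C8=C9 alkene. The end game would be reduction, aroylation, epoxidation and deprotection, so it would be about two steps shorter and would avoid the alkene shift.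
- Weak points: A4 is a cyclohepta-2,5-dienone whose C7 and C10 methylene groups are doubly activated, so it can slip into conjugation under the Lewis-acidic conditions. An aluminium enolate is a weak nucleophile toward a hindered isopropyl ketone, and the aldol is reversible. Only C1 is set by the catalyst; C4 and C5 depend on an aldol transition state for which there is no basis to predict the required isomer (C4–O syn to C5–C6, cis fusion).
- Comparison: the chosen plan answers the shorter end game with stereospecific transfer from a Sharpless epoxide and with stable acyclic precursors.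

**Alternative 3:** silicon-tethered de Mayo ring expansion. The cut is C5–C6 and C1–C10, with later fragmentation of C6–C10. Irradiation of tethered enone A6 would join the enol ether carbons C6=C10 of the dione to the cyclopentene C5=C1; fluoride would remove the tether and trigger retro-aldol cleavage of C6–C10 to give dione A7.
- Merits: the tether fixes regiochemistry and delivers C6 to the face of the C4 oxygen, the cyclobutane guarantees the cis fusion, and the C9 carbonyl marks where the alkene belongs. This control of the fusion is at least as secure as in the chosen plan.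
- Weak points: A7 lacks the C8 methyl group and has two ketones in a 1,4-relationship that must be told apart. Methylation at C8 rather than C10 and conversion of the C9 ketone into the C8=C9 alkene add four or five steps. The free tertiary alcohol is an aldol of the C6 ketone. The absolute configuration rests on an enantioenriched tertiary cyclopentenol for which no short asymmetric route exists.
- Comparison: the chosen plan brings all fifteen skeletal carbons, including the C8 methyl group, through the key step and controls the absolute configuration.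

Key step: step 13

Remark: the target is read from its stereodescriptors as the cis-fused bicycle (C1–CH3 and H5 on the same face), commercial neryl acetate 1 is taken as the pure (2Z) isomer, and compound names use azulene numbering (skeleton C4, C5, C6, C7, C8, C9, C10, C1 = positions 3, 3a, 4, 5, 6, 7, 8, 8a).

## Route

Step 1
Reactants: 1 neryl acetate [(2Z)-3,7-dimethylocta-2,6-dien-1-yl acetate]
Product: 3 (2Z)-3-methyl-6-oxohex-2-en-1-yl acetate, via ozonide 2 (not isolated)
Conditions: O3 (1.0 equiv), CH2Cl2/pyridine, −78 °C; then Me2S, −78 °C to rt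
Reagents that add atoms: ozone, [O-][O+]=O
Why: Chemoselective ozonolysis; the isopropylidene alkene is the more electron-rich one because the C2=C3 alkene is deactivated by the allylic acetate, so one equivalent of ozone should cleave only the distal double bond and leave the (Z)-alkene intact.

Step 2
Reactants: 3 (2Z)-3-methyl-6-oxohex-2-en-1-yl acetate; 4 dimethyl (1-diazo-2-oxopropyl)phosphonate
Product: 6 (2Z)-3-methylhept-2-en-6-yn-1-ol, via alkynyl acetate 5 (not isolated)
Conditions: K2CO3, MeOH, 0 °C to rt
Reagents that add atoms: none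
Why: Ohira–Bestmann (Seyferth–Gilbert) homologation turns the aldehyde into the terminal alkyne, and the same methanolic carbonate removes the acetate by transesterification, so the allylic alcohol is freed without a separate step.

Step 3
Reactants: 6 (2Z)-3-methylhept-2-en-6-yn-1-ol
Product: 7 (2Z)-3-methylhept-2-en-6-ynal
Conditions: TEMPO (10 mol%), PhI(OAc)2, CH2Cl2, 0 °C to rt
Reagents that add atoms: none
Why: Oxoammonium (TEMPO/PhI(OAc)2) oxidation of a primary allylic alcohol; the medium is neither basic nor strongly acidic, so the neral-type (Z)-enal should form without Z/E isomerisation, and the alkyne is inert.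

Step 4
Reactants: 7 (2Z)-3-methylhept-2-en-6-ynal; 8 1,1-diiodoethane
Product: 9 (5Z,7E)-5-methylnona-5,7-dien-1-yne
Conditions: CrCl2 (6 equiv), THF, 0 °C to rt
Reagents that add atoms: none
Why: Takai–Utimoto alkylidenation; the gem-dichromium reagent formed from 8 and CrCl2 (divalent chromium) adds to the aldehyde and eliminates to the (E)-alkene, and the base-free conditions spare the terminal alkyne and the (Z)-trisubstituted alkene.

Step 5
Reactants: 9 (5Z,7E)-5-methylnona-5,7-dien-1-yne; 10 ethyl chloroformate
Product: 12 ethyl (6Z,8E)-6-methyldeca-6,8-dien-2-ynoate, via lithium acetylide 11 (not isolated)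
Conditions: n-BuLi, THF, −78 °C; then 10, −78 to 0 °C
Reagents that add atoms: none
Why: Deprotonation of the terminal alkyne and C-acylation of the acetylide with a chloroformate; acid–base reaction at −78 °C is far faster than any addition of the alkyllithium to the diene.

Step 6
Reactants: 12 ethyl (6Z,8E)-6-methyldeca-6,8-dien-2-ynoate; 13 isopropylmagnesium bromide
Product: 14 ethyl (2E,6Z,8E)-6-methyl-3-(propan-2-yl)deca-2,6,8-trienoate
Conditions: 13, CuBr·SMe2 (1:1), THF, −78 °C; then 12, −78 °C; NH4Cl, −78 °C
Reagents that add atoms: none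
Why: Conjugate addition of an organocopper reagent to an ynoate (syn-carbocupration); isopropyl and copper add to the same side, so after protonation with retention the ester is trans to isopropyl, and the cold quench prevents equilibration through the allenolate.

Step 7
Reactants: 14 ethyl (2E,6Z,8E)-6-methyl-3-(propan-2-yl)deca-2,6,8-trienoate
Product: 15 (2E,6Z,8E)-6-methyl-3-(propan-2-yl)deca-2,6,8-trien-1-ol
Conditions: i-Bu2AlH (2.5 equiv), CH2Cl2, −78 °C
Reagents that add atoms: none
Why: 1,2-Reduction of an α,β-unsaturated ester to the allylic alcohol with an aluminium hydride; no alkene geometry is touched.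

Step 8
Reactants: 15 (2E,6Z,8E)-6-methyl-3-(propan-2-yl)deca-2,6,8-trien-1-ol
Product: 16 [(2R,3R)-3-[(3Z,5E)-3-methylhepta-3,5-dien-1-yl]-3-(propan-2-yl)oxiran-2-yl]methanol
Conditions: Ti(OiPr)4 (10 mol%), D-(−)-diethyl tartrate (12 mol%), t-BuOOH, 4 Å MS, CH2Cl2, −20 °C
Reagents that add atoms: tert-butyl hydroperoxide, CC(C)(C)OO
Why: Sharpless asymmetric epoxidation of a 3,3-disubstituted primary allylic alcohol; the D-(−)-tartrate delivers oxygen to the face that gives the (2R,3R) epoxide (the mirror image of the geraniol/L-(+)-tartrate case), which sets C4 and C5 together, and the diene is not epoxidised because it lacks a directing hydroxyl group.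

Step 9
Reactants: 16 [(2R,3R)-3-[(3Z,5E)-3-methylhepta-3,5-dien-1-yl]-3-(propan-2-yl)oxiran-2-yl]methanol
Product: 17 (2S,3R)-3-[(3Z,5E)-3-methylhepta-3,5-dien-1-yl]-3-(propan-2-yl)oxirane-2-carbaldehyde
Conditions: Dess–Martin periodinane, pyridine, CH2Cl2, 0 °C to rt
Reagents that add atoms: none
Why: Dess–Martin oxidation of a primary epoxy alcohol under buffered conditions; the epoxide and the diene are inert, and the change of descriptor at C2 reflects only the new substituent priority.

Step 10
Reactants: 17 (2S,3R)-3-[(3Z,5E)-3-methylhepta-3,5-dien-1-yl]-3-(propan-2-yl)oxirane-2-carbaldehyde; 18 methylmagnesium bromide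
Product: 19 1-[(2R,3R)-3-[(3Z,5E)-3-methylhepta-3,5-dien-1-yl]-3-(propan-2-yl)oxiran-2-yl]ethan-1-ol (both carbinol epimers)
Conditions: 18, THF, −78 °C; NH4Cl
Reagents that add atoms: none
Why: Grignard addition to an aldehyde, which is much faster than epoxide opening at −78 °C; the new carbinol centre is removed in the next step, so its configuration is immaterial.

Step 11
Reactants: 19 1-[(2R,3R)-3-[(3Z,5E)-3-methylhepta-3,5-dien-1-yl]-3-(propan-2-yl)oxiran-2-yl]ethan-1-ol
Product: 20 1-[(2S,3R)-3-[(3Z,5E)-3-methylhepta-3,5-dien-1-yl]-3-(propan-2-yl)oxiran-2-yl]ethan-1-one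
Conditions: Dess–Martin periodinane, pyridine, CH2Cl2, 0 °C to rt
Reagents that add atoms: none
Why: Dess–Martin oxidation of a secondary alcohol to the methyl ketone; both carbinol epimers converge on one epoxy ketone.

Step 12
Reactants: 20 1-[(2S,3R)-3-[(3Z,5E)-3-methylhepta-3,5-dien-1-yl]-3-(propan-2-yl)oxiran-2-yl]ethan-1-one
Product: 22 triethyl({1-[(2S,3R)-3-[(3Z,5E)-3-methylhepta-3,5-dien-1-yl]-3-(propan-2-yl)oxiran-2-yl]ethenyl}oxy)silane, via sodium enolate 21 (not isolated)
Conditions: NaN(SiMe3)2, THF, −78 °C; then Et3SiCl, Et3N, −78 °C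
Reagents that add atoms: chlorotriethylsilane, CC[Si](Cl)(CC)CC
Why: Kinetic enolisation and O-silylation; the amide base removes a methyl proton, because the proton on the epoxide carbon is poorly acidic, and the enol silane is formed under basic conditions that leave the epoxide closed.

Step 13
Reactants: 22 triethyl({1-[(2S,3R)-3-[(3Z,5E)-3-methylhepta-3,5-dien-1-yl]-3-(propan-2-yl)oxiran-2-yl]ethenyl}oxy)silane
Product: 23 (3R,3aR,6R,8aS)-6,8a-dimethyl-3-(propan-2-yl)-3-[(triethylsilyl)oxy]-2,3,3a,5,6,8a-hexahydroazulen-4(1H)-one
Conditions: Et3SiOTf (10 mol%), CH2Cl2, −78 °C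
Reagents that add atoms: none
Why: The silyl triflate silylates the epoxide oxygen, and the C5–O bond, which is allylic to the enol silane, ionises as the diene terminus C1 attacks C5 from the side opposite the leaving oxygen; the developing 2-silyloxyallyl cation C5–C6–C7 closes onto C8 in the same event, and loss of the silyl group from the C6 oxonium gives the ketone and returns the catalyst, while the C4 oxygen keeps the silyl group it received at the start. The closest known reaction type is the Lewis-acid-initiated intramolecular (4+3) cycloaddition of epoxy enol silanes with tethered dienes and furans, which proceeds with transfer of the epoxide configuration. The five-membered ring closes by the C1–C5 bond through the tether C2–C3–C4 (exo with respect to the C1=C10 alkene, both epoxide carbons ending inside the new ring), and the seven-membered ring closes by the C7–C8 bond as the (4+3) union of the diene C1=C10–C9=C8 with the three-carbon cation. C4 is not touched and keeps its configuration, and C5 is set by inversion at the epoxide carbon. C1 is set relative to C5 by the (Z)-geometry of C1=C10, which puts the tether on the inside of the s-cis diene so that it can span to C5 only when the cation lies over the diene (compact arrangement), and this gives the cis ring fusion. C8 follows from suprafacial addition to the (E)-C8=C9 alkene, which places its methyl group cis to the C1 methyl group. The step needs cis fusion, full chirality transfer and seven-ring closure in preference to capture of the cation at C10 or proton loss; the low temperature, the catalytic amount of a non-nucleophilic silyl triflate and the fixed diene geometry are what should secure them.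

Step 14
Reactants: 23 (3R,3aR,6R,8aS)-6,8a-dimethyl-3-(propan-2-yl)-3-[(triethylsilyl)oxy]-2,3,3a,5,6,8a-hexahydroazulen-4(1H)-one
Product: 24 (3R,3aS,4R,6R,8aS)-6,8a-dimethyl-3-(propan-2-yl)-3-[(triethylsilyl)oxy]-1,2,3,3a,4,5,6,8a-octahydroazulen-4-ol
Conditions: NaBH4, MeOH/CH2Cl2, 0 °C
Reagents that add atoms: none
Why: Borohydride reduction of a ketone under substrate control; the hydride should add to the convex face of the cis-fused bicycle, anti to the C4 silyloxy group that sits in the fold, which places the C6 hydroxyl syn to the C4 oxygen (4R); the silyl ether keeps the β-oxygenated ketone from retro-aldol cleavage.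

Step 15
Reactants: 24 (3R,3aS,4R,6R,8aS)-6,8a-dimethyl-3-(propan-2-yl)-3-[(triethylsilyl)oxy]-1,2,3,3a,4,5,6,8a-octahydroazulen-4-ol
Product: 25 (3R,3aS,4R,6R,8aS)-6,8a-dimethyl-3-(propan-2-yl)-1,2,3,3a,4,5,6,8a-octahydroazulene-3,4-diol
Conditions: Bu4NF, THF, 0 °C to rt
Reagents that add atoms: none
Why: Fluoride cleavage of a triethylsilyl ether; with C6 reduced, the free tertiary alcohol is no longer an aldol and is stable to the basic fluoride.

Step 16
Reactants: 25 (3R,3aS,4R,6R,8aS)-6,8a-dimethyl-3-(propan-2-yl)-1,2,3,3a,4,5,6,8a-octahydroazulene-3,4-diol; 26 4-(benzyloxy)benzoyl chloride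
Product: 27 (3R,3aS,4R,6R,8aS)-3-hydroxy-6,8a-dimethyl-3-(propan-2-yl)-1,2,3,3a,4,5,6,8a-octahydroazulen-4-yl 4-(benzyloxy)benzoate
Conditions: 26 (1.5 equiv), DMAP, Et3N, CH2Cl2, rt
Reagents that add atoms: none
Why: DMAP-catalysed acylation with an acid chloride; only the secondary C6 hydroxyl can react because the C4 alcohol is tertiary, and the benzyl ether on the phenol cannot transfer an acyl group.

Step 17
Reactants: 27 (3R,3aS,4R,6R,8aS)-3-hydroxy-6,8a-dimethyl-3-(propan-2-yl)-1,2,3,3a,4,5,6,8a-octahydroazulen-4-yl 4-(benzyloxy)benzoate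
Product: 28 (3R,3aS,4R,8aS)-3-hydroxy-6,8a-dimethyl-3-(propan-2-yl)-1,2,3,3a,4,5,8,8a-octahydroazulen-4-yl 4-(benzyloxy)benzoate
Conditions: RuHCl(CO)(PPh3)3 (10 mol%), toluene, 100 °C
Reagents that add atoms: none
Why: Alkene isomerisation by a ruthenium hydride (hydrometalation and β-hydride elimination); Ru–H should add across C9=C10 with the metal on C9, away from quaternary C1, on the face that carries H8 (opposite both methyl groups), and elimination of H8 gives the more stable trisubstituted C8=C9 alkene, which binds the catalyst less well and could move on only through a tertiary alkyl at C8.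

Step 18
Reactants: 28 (3R,3aS,4R,8aS)-3-hydroxy-6,8a-dimethyl-3-(propan-2-yl)-1,2,3,3a,4,5,8,8a-octahydroazulen-4-yl 4-(benzyloxy)benzoate
Product: 29 (3R,3aS,4R,6R,7S,8aS)-6,7-epoxy-3-hydroxy-6,8a-dimethyl-3-(propan-2-yl)decahydroazulen-4-yl 4-(benzyloxy)benzoate
Conditions: dimethyldioxirane, acetone, 0 °C
Reagents that add atoms: dimethyldioxirane, CC1(C)OO1
Why: Electrophilic epoxidation of a trisubstituted alkene by a dioxirane; the oxidant should approach the convex face, anti to the C6 aroyloxy group and the five-membered ring in the fold, which places the oxygen cis to the C1 methyl group and H5 (6R,7S), and the neutral medium spares the acid-labile epoxide.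

Step 19
Reactants: 29 (3R,3aS,4R,6R,7S,8aS)-6,7-epoxy-3-hydroxy-6,8a-dimethyl-3-(propan-2-yl)decahydroazulen-4-yl 4-(benzyloxy)benzoate
Product: 30 (3R,3aS,4R,6R,7S,8aS)-6,7-epoxy-3-hydroxy-6,8a-dimethyl-3-(propan-2-yl)decahydroazulen-4-yl 4-hydroxybenzoate
Conditions: H2 (1 atm), Pd/C (10%), EtOAc, rt
Reagents that add atoms: none
Why: Hydrogenolysis of a benzyl aryl ether over palladium on carbon; no alkene remains, and the non-benzylic epoxide and the benzoate ester are not cleaved under neutral conditions.

## Compound list

1 | neryl acetate, (2Z)-3,7-dimethylocta-2,6-dien-1-yl acetate | CC(C)=CCC/C(C)=C\COC(C)=O | starting material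
2 | (2Z)-5-(5,5-dimethyl-1,2,4-trioxolan-3-yl)-3-methylpent-2-en-1-yl acetate (ozonide) | CC1(C)OOC(CC/C(C)=C\COC(C)=O)O1 | intermediate (not isolated)
3 | (2Z)-3-methyl-6-oxohex-2-en-1-yl acetate | O=CCC/C(C)=C\COC(C)=O | intermediate
4 | dimethyl (1-diazo-2-oxopropyl)phosphonate | CC(=O)C(=[N+]=[N-])P(=O)(OC)OC | starting material
5 | (2Z)-3-methylhept-2-en-6-yn-1-yl acetate | C#CCC/C(C)=C\COC(C)=O | intermediate (not isolated)
6 | (2Z)-3-methylhept-2-en-6-yn-1-ol | C#CCC/C(C)=C\CO | intermediate
7 | (2Z)-3-methylhept-2-en-6-ynal | C#CCC/C(C)=C\C=O | intermediate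
8 | 1,1-diiodoethane | CC(I)I | starting material
9 | (5Z,7E)-5-methylnona-5,7-dien-1-yne | C#CCC/C(C)=C\C=C\C | intermediate
10 | ethyl chloroformate | CCOC(Cl)=O | starting material
11 | [(5Z,7E)-5-methylnona-5,7-dien-1-yn-1-yl]lithium | [Li]C#CCC/C(C)=C\C=C\C | intermediate (not isolated)
12 | ethyl (6Z,8E)-6-methyldeca-6,8-dien-2-ynoate | CCOC(=O)C#CCC/C(C)=C\C=C\C | intermediate
13 | isopropylmagnesium bromide | CC(C)[Mg]Br | starting material
14 | ethyl (2E,6Z,8E)-6-methyl-3-(propan-2-yl)deca-2,6,8-trienoate | CCOC(=O)/C=C(\CC/C(C)=C\C=C\C)C(C)C | intermediate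
15 | (2E,6Z,8E)-6-methyl-3-(propan-2-yl)deca-2,6,8-trien-1-ol | OC/C=C(\CC/C(C)=C\C=C\C)C(C)C | intermediate
16 | [(2R,3R)-3-[(3Z,5E)-3-methylhepta-3,5-dien-1-yl]-3-(propan-2-yl)oxiran-2-yl]methanol | CC(C)[C@@]1(CC/C(C)=C\C=C\C)O[C@@H]1CO | intermediate
17 | (2S,3R)-3-[(3Z,5E)-3-methylhepta-3,5-dien-1-yl]-3-(propan-2-yl)oxirane-2-carbaldehyde | CC(C)[C@@]1(CC/C(C)=C\C=C\C)O[C@@H]1C=O | intermediate
18 | methylmagnesium bromide | C[Mg]Br | starting material
19 | 1-[(2R,3R)-3-[(3Z,5E)-3-methylhepta-3,5-dien-1-yl]-3-(propan-2-yl)oxiran-2-yl]ethan-1-ol, both carbinol epimers | CC(C)[C@@]1(CC/C(C)=C\C=C\C)O[C@@H]1C(C)O | intermediate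
20 | 1-[(2S,3R)-3-[(3Z,5E)-3-methylhepta-3,5-dien-1-yl]-3-(propan-2-yl)oxiran-2-yl]ethan-1-one | CC(C)[C@@]1(CC/C(C)=C\C=C\C)O[C@@H]1C(C)=O | intermediate
21 | sodium 1-[(2S,3R)-3-[(3Z,5E)-3-methylhepta-3,5-dien-1-yl]-3-(propan-2-yl)oxiran-2-yl]ethen-1-olate | CC(C)[C@@]1(CC/C(C)=C\C=C\C)O[C@@H]1C(=C)O[Na] | intermediate (not isolated)
22 | triethyl({1-[(2S,3R)-3-[(3Z,5E)-3-methylhepta-3,5-dien-1-yl]-3-(propan-2-yl)oxiran-2-yl]ethenyl}oxy)silane | CC(C)[C@@]1(CC/C(C)=C\C=C\C)O[C@@H]1C(=C)O[Si](CC)(CC)CC | intermediate
23 | (3R,3aR,6R,8aS)-6,8a-dimethyl-3-(propan-2-yl)-3-[(triethylsilyl)oxy]-2,3,3a,5,6,8a-hexahydroazulen-4(1H)-one | CC(C)[C@]1(O[Si](CC)(CC)CC)CC[C@@]2(C)C=C[C@H](C)CC(=O)[C@H]21 | intermediate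
24 | (3R,3aS,4R,6R,8aS)-6,8a-dimethyl-3-(propan-2-yl)-3-[(triethylsilyl)oxy]-1,2,3,3a,4,5,6,8a-octahydroazulen-4-ol | CC(C)[C@]1(O[Si](CC)(CC)CC)CC[C@@]2(C)C=C[C@H](C)C[C@@H](O)[C@H]21 | intermediate
25 | (3R,3aS,4R,6R,8aS)-6,8a-dimethyl-3-(propan-2-yl)-1,2,3,3a,4,5,6,8a-octahydroazulene-3,4-diol | CC(C)[C@]1(O)CC[C@@]2(C)C=C[C@H](C)C[C@@H](O)[C@H]21 | intermediate
26 | 4-(benzyloxy)benzoyl chloride | O=C(Cl)c1ccc(OCc2ccccc2)cc1 | starting material
27 | (3R,3aS,4R,6R,8aS)-3-hydroxy-6,8a-dimethyl-3-(propan-2-yl)-1,2,3,3a,4,5,6,8a-octahydroazulen-4-yl 4-(benzyloxy)benzoate | CC(C)[C@]1(O)CC[C@@]2(C)C=C[C@H](C)C[C@@H](OC(=O)c3ccc(OCc4ccccc4)cc3)[C@H]21 | intermediate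
28 | (3R,3aS,4R,8aS)-3-hydroxy-6,8a-dimethyl-3-(propan-2-yl)-1,2,3,3a,4,5,8,8a-octahydroazulen-4-yl 4-(benzyloxy)benzoate | CC(C)[C@]1(O)CC[C@@]2(C)CC=C(C)C[C@@H](OC(=O)c3ccc(OCc4ccccc4)cc3)[C@H]21 | intermediate
29 | (3R,3aS,4R,6R,7S,8aS)-6,7-epoxy-3-hydroxy-6,8a-dimethyl-3-(propan-2-yl)decahydroazulen-4-yl 4-(benzyloxy)benzoate | CC(C)[C@]1(O)CC[C@@]2(C)C[C@@H]3O[C@]3(C)C[C@@H](OC(=O)c3ccc(OCc4ccccc4)cc3)[C@H]21 | intermediate
30 | (3R,3aS,4R,6R,7S,8aS)-6,7-epoxy-3-hydroxy-6,8a-dimethyl-3-(propan-2-yl)decahydroazulen-4-yl 4-hydroxybenzoate | CC(C)[C@]1(O)CC[C@@]2(C)C[C@@H]3O[C@]3(C)C[C@@H](OC(=O)c3ccc(O)cc3)[C@H]21 | target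

## Step count and least certain steps

Total step count: 19. Longest linear sequence: 19 steps, from neryl acetate 1 to 30; the route is fully linear, and 4, 8, 10, 13, 18 and 26 are purchased.

**Step 13 (key step).** The (3Z)-trisubstituted diene may populate its s-cis form too little. Ionisation of the epoxide would then be answered by a 1,2-shift, by capture at C1 alone followed by proton loss, or by closure of the allyl cation at C10 to a five-membered ring; a longer-lived cation would also erode the chirality transfer. The fallback generates the three-carbon cation by the base-mediated Föhlisch-type cyclisation of an α-halo ketone, a mode with wide precedent for tethered acyclic dienes. It sets out from epoxy ketone 20. MgBr2·OEt2 (Et2O, −20 °C) should open the epoxide at the carbonyl-activated C5 to give (3R,4R,7Z,9E)-3-bromo-4-hydroxy-7-methyl-4-(propan-2-yl)undeca-7,9-dien-2-one F1. Et3SiOTf with 2,6-lutidine (CH2Cl2, −78 °C) should silylate the tertiary alcohol to give (3R,4R,7Z,9E)-3-bromo-7-methyl-4-(propan-2-yl)-4-[(triethylsilyl)oxy]undeca-7,9-dien-2-one F2. Et3N in CF3CH2OH (0 °C to rt) should ionise the bromide to the oxyallyl cation, which the diene traps to come back to the route at cycloadduct 23. The cost is that C5 is no longer set by inversion but by the C4 stereocentre, so the ring fusion becomes a matter of diastereoselection.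

**Step 17.** The isomerisation may stall, because insertion into a hindered cis-disubstituted ring alkene is slow and must occur on the face bearing H8, or it may run on past C8 toward C7. The fallback fixes the alkene position through carbonyl chemistry and sets out from cycloadduct 23.
- Kinetic enolisation at C7 with LiN(iPr)2 (THF, −78 °C) and Mukaiyama dehydrogenation with N-tert-butylbenzenesulfinimidoyl chloride should give (3R,3aR,8aS)-6,8a-dimethyl-3-(propan-2-yl)-3-[(triethylsilyl)oxy]-2,3,3a,8a-tetrahydroazulen-4(1H)-one F3.
- Li in NH3/THF (−78 °C) should reduce the linear dienone at its terminus C10, and kinetic protonation of the dienolate at C7 with NH4Cl should give (3R,3aR,8aS)-6,8a-dimethyl-3-(propan-2-yl)-3-[(triethylsilyl)oxy]-2,3,3a,5,8,8a-hexahydroazulen-4(1H)-one F4, with the alkene at C8=C9.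
- NaBH4 (MeOH, −20 °C) should give (3R,3aS,4R,8aS)-6,8a-dimethyl-3-(propan-2-yl)-3-[(triethylsilyl)oxy]-1,2,3,3a,4,5,8,8a-octahydroazulen-4-ol F5.
- Bu4NF (THF) should give (3R,3aS,4R,8aS)-6,8a-dimethyl-3-(propan-2-yl)-1,2,3,3a,4,5,8,8a-octahydroazulene-3,4-diol F6.
- Acylation with 26 (DMAP, Et3N, CH2Cl2) comes back to the route at 28.

**Step 18.** Facial selectivity may be poor if the C1 methyl group, homoallylic to C9, shields the convex face more than the ester shields the other. The fallback is a halohydrin sequence, which puts the epoxide oxygen on the face opposite to the one the electrophile attacks. It sets out from 28. N-Bromosuccinimide in aqueous acetone (0 °C) should form the bromonium ion on the face the dioxirane preferred; water opens it at tertiary C8 from the other side to give (3R,3aS,4R,6R,7R,8aS)-7-bromo-3,6-dihydroxy-6,8a-dimethyl-3-(propan-2-yl)decahydroazulen-4-yl 4-(benzyloxy)benzoate F7. NaH (THF, 0 °C) closes the C8 alkoxide onto C9 with inversion and comes back to the route at 29.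

**Step 14.** Hydride attack from the fold side would give the C6 epimer. The fallback is chelation-controlled reduction and sets out from 23. HF·pyridine (THF, 0 °C) should remove the silyl group under non-basic conditions to give (3R,3aR,6R,8aS)-3-hydroxy-6,8a-dimethyl-3-(propan-2-yl)-2,3,3a,5,6,8a-hexahydroazulen-4(1H)-one F8. Narasaka–Prasad reduction (Et2BOMe, NaBH4, THF/MeOH, −78 °C) ties the C4 oxygen and the C6 carbonyl into a boron chelate inside the fold, so that external hydride adds from the convex face to give the syn diol and comes back to the route at 25.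

## Further compounds

F1 | step 13 | (3R,4R,7Z,9E)-3-bromo-4-hydroxy-7-methyl-4-(propan-2-yl)undeca-7,9-dien-2-one | CC(C)[C@](O)(CC/C(C)=C\C=C\C)[C@@H](Br)C(C)=O
F2 | step 13 | (3R,4R,7Z,9E)-3-bromo-7-methyl-4-(propan-2-yl)-4-[(triethylsilyl)oxy]undeca-7,9-dien-2-one | CC(C)[C@](O[Si](CC)(CC)CC)(CC/C(C)=C\C=C\C)[C@@H](Br)C(C)=O
F3 | step 17 | (3R,3aR,8aS)-6,8a-dimethyl-3-(propan-2-yl)-3-[(triethylsilyl)oxy]-2,3,3a,8a-tetrahydroazulen-4(1H)-one | CC(C)[C@]1(O[Si](CC)(CC)CC)CC[C@@]2(C)C=CC(C)=CC(=O)[C@H]21
F4 | step 17 | (3R,3aR,8aS)-6,8a-dimethyl-3-(propan-2-yl)-3-[(triethylsilyl)oxy]-2,3,3a,5,8,8a-hexahydroazulen-4(1H)-one | CC(C)[C@]1(O[Si](CC)(CC)CC)CC[C@@]2(C)CC=C(C)CC(=O)[C@H]21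
F5 | step 17 | (3R,3aS,4R,8aS)-6,8a-dimethyl-3-(propan-2-yl)-3-[(triethylsilyl)oxy]-1,2,3,3a,4,5,8,8a-octahydroazulen-4-ol | CC(C)[C@]1(O[Si](CC)(CC)CC)CC[C@@]2(C)CC=C(C)C[C@@H](O)[C@H]21
F6 | step 17 | (3R,3aS,4R,8aS)-6,8a-dimethyl-3-(propan-2-yl)-1,2,3,3a,4,5,8,8a-octahydroazulene-3,4-diol | CC(C)[C@]1(O)CC[C@@]2(C)CC=C(C)C[C@@H](O)[C@H]21
F7 | step 18 | (3R,3aS,4R,6R,7R,8aS)-7-bromo-3,6-dihydroxy-6,8a-dimethyl-3-(propan-2-yl)decahydroazulen-4-yl 4-(benzyloxy)benzoate | CC(C)[C@]1(O)CC[C@@]2(C)C[C@@H](Br)[C@@](O)(C)C[C@@H](OC(=O)c3ccc(OCc4ccccc4)cc3)[C@H]21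
F8 | step 14 | (3R,3aR,6R,8aS)-3-hydroxy-6,8a-dimethyl-3-(propan-2-yl)-2,3,3a,5,6,8a-hexahydroazulen-4(1H)-one | CC(C)[C@]1(O)CC[C@@]2(C)C=C[C@H](C)CC(=O)[C@H]21
A1 | alternative 1 | methyl 2-diazobut-3-enoate | C=CC(=[N+]=[N-])C(=O)OC
A2 | alternative 1 | 2-{1-[(tert-butyldimethylsilyl)oxy]ethenyl}-3-methylcyclopent-2-en-1-one | C=C(O[Si](C)(C)C(C)(C)C)C1=C(C)CCC1=O
A3 | alternative 1 | methyl (8aS)-4-[(tert-butyldimethylsilyl)oxy]-8a-methyl-3-oxo-1,2,3,5,8,8a-hexahydroazulene-6-carboxylate | COC(=O)C1=CC[C@]2(C)CCC(=O)C2=C(O[Si](C)(C)C(C)(C)C)C1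
A4 | alternative 2 | 6-methyl-3-(4-methyl-3-oxopentyl)cyclohepta-2,5-dien-1-one | CC(C)C(=O)CCC1=CC(=O)CC(C)=CC1
A5 | alternative 2 | (3R,3aR,8aS)-3-hydroxy-6,8a-dimethyl-3-(propan-2-yl)-2,3,3a,5,8,8a-hexahydroazulen-4(1H)-one | CC(C)[C@]1(O)CC[C@@]2(C)CC=C(C)CC(=O)[C@H]21
A6 | alternative 3 | 3-{[{[(1R)-3-methyl-1-(propan-2-yl)cyclopent-2-en-1-yl]oxy}di(propan-2-yl)silyl]oxy}cyclopent-2-en-1-one | CC(C)[C@]1(O[Si](C(C)C)(C(C)C)OC2=CC(=O)CC2)CCC(C)=C1
A7 | alternative 3 | (3R,3aR,8aS)-3-hydroxy-8a-methyl-3-(propan-2-yl)octahydroazulene-4,7-dione | CC(C)[C@]1(O)CC[C@@]2(C)CC(=O)CCC(=O)[C@H]21
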